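## Retrosynthetic overview

1. Target 17 ⇐ benzoylation of the C6 hydroxyl of 16 ⇐ Pd(0)/acetic acid cis-1,4 opening of vinyl epoxide 14 (C5–C6 epoxide beside C3=C4), which places C3–OAc and C6–OH on the face of the C1 hydroxyl.
2. 14 ⇐ inversion of C2 by oxidation to epoxy enone 11, C1–OH-directed hydride delivery and acetylation; this is done while C3 is still an alkene carbon, so the ketone has no α-stereocentre to lose.
3. Epoxide 9 ⇐ C1–OH-directed epoxidation of C5=C6 in diene 8 ⇐ C2–O silylation, ester reduction and C7 benzoylation of ester 4.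
4. Structural basis: the ring C1–C6 with its quaternary carbinol C1 and the attached C7 is the ring, ipso carbon and carboxyl carbon of benzoic acid. Enzymatic ipso,ortho cis-dihydroxylation (1 + 2 → 3) sets C1 in the target's configuration and leaves the C3–C6 diene for later oxygenation.
5. Ring order: no ring is built. The only carbocycle is the benzene ring of 1, dearomatised in step 1; the oxirane of 9–14 is temporary and is opened in step 11.

Key step: step 1

Convention: atoms are numbered as in the target throughout (C1 quaternary carbinol, C7 its CH2, C2 and C3 the acetoxy carbons, C4=C5, C6 the benzoyloxy carbon). α is the ring face carrying the C1 hydroxyl, β the face carrying C7.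

Assumption: the cis-diol-dehydrogenase-deficient strain Ralstonia eutropha B9 is obtained from a culture collection and is treated as the biocatalyst, with fructose as its carbon and electron source.

## Route

Step 1
Reactants: 1 benzoic acid; 2 dioxygen
Product: 3 (1S,2R)-1,2-dihydroxycyclohexa-3,5-diene-1-carboxylic acid
Conditions: R. eutropha B9 whole cells, sodium benzoate feed, fructose mineral medium, air, pH 7, 30 °C; then acidify to pH 3 at 0 °C, EtOAc extraction
Reagents that add atoms: dioxygen (2), O=O
Why: Benzoate 1,2-dioxygenase, a Rieske non-haem iron enzyme, binds O2 at its mononuclear iron site, takes two electrons from NADH through its [2Fe–2S] cluster and should pass both oxygen atoms to the same face of the C1=C2 bond of bound benzoate, forming C1–O and C2–O suprafacially. The closest known reaction type is Rieske-dioxygenase arene cis-dihydroxylation, and the ipso,ortho mode on benzoate in dehydrogenase-deficient strains is known chemistry. No ring is closed, because the carbocycle is the benzene ring itself, converted into a cyclohexa-3,5-diene. Both new stereocentres, C1 (S, tertiary OH beside the carboxyl carbon C7) and C2 (R, OH cis to C1–OH), are fixed by the active site, which anchors the carboxylate and presents one enantiotopic ortho carbon and one ring face to the iron-bound oxygen. The step needs ipso,ortho regioselectivity, enantioselectivity and survival of the diol; the first two come from the enzyme, the third from the missing diol dehydrogenase (no rearomatisation to catechol) and from a cold, brief acidification of the acid-sensitive diene diol.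

Step 2
Reactants: 3 (1S,2R)-1,2-dihydroxycyclohexa-3,5-diene-1-carboxylic acid
Product: 4 methyl (1S,2R)-1,2-dihydroxycyclohexa-3,5-diene-1-carboxylate
Conditions: TMSCHN2, MeOH/toluene, 0 °C
Reagents that add atoms: trimethylsilyldiazomethane, C[Si](C)(C)C=[N+]=[N-]
Why: Diazoalkane esterification methylates the carboxylic acid under essentially neutral conditions, which should spare the dehydration-prone diene diol and touches no stereocentre.

Step 3
Reactants: 4 methyl (1S,2R)-1,2-dihydroxycyclohexa-3,5-diene-1-carboxylate
Product: 5 methyl (1S,2R)-2-(tert-butyldimethylsilyloxy)-1-hydroxycyclohexa-3,5-diene-1-carboxylate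
Conditions: TBSOTf (1.05 equiv), 2,6-lutidine, CH2Cl2, −78 °C
Reagents that add atoms: tert-butyldimethylsilyl triflate, CC(C)(C)[Si](C)(C)OS(=O)(=O)C(F)(F)F
Why: Silyl ether formation with a limiting amount of silyl triflate at low temperature should select the secondary C2 hydroxyl over the tertiary C1 hydroxyl, which must stay free as the directing group for steps 6 and 9.

Step 4
Reactants: 5 methyl (1S,2R)-2-(tert-butyldimethylsilyloxy)-1-hydroxycyclohexa-3,5-diene-1-carboxylate
Product: 6 (1R,6R)-6-(tert-butyldimethylsilyloxy)-1-(hydroxymethyl)cyclohexa-2,4-dien-1-ol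
Conditions: DIBAL-H (4 equiv), CH2Cl2, −78 → 0 °C; Rochelle salt work-up
Reagents that add atoms: none
Why: Hydride reduction of the α-hydroxy ester to the primary alcohol turns C7 into CH2OH; the aluminium alkoxides formed are poorly basic, so the diene and the silyl ether should not be disturbed.

Step 5
Reactants: 6 (1R,6R)-6-(tert-butyldimethylsilyloxy)-1-(hydroxymethyl)cyclohexa-2,4-dien-1-ol; 7 benzoyl chloride
Product: 8 [(1R,6R)-6-(tert-butyldimethylsilyloxy)-1-hydroxycyclohexa-2,4-dien-1-yl]methyl benzoate
Conditions: BzCl (1.1 equiv), pyridine, CH2Cl2, 0 °C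
Reagents that add atoms: benzoyl chloride (7), O=C(Cl)c1ccccc1
Why: Acylation should occur at the primary C7 hydroxyl only, the tertiary C1 hydroxyl being inert to an acid chloride in pyridine at 0 °C; it also removes a homoallylic hydroxyl that could misdirect step 6 to the β face.

Step 6
Reactants: 8 [(1R,6R)-6-(tert-butyldimethylsilyloxy)-1-hydroxycyclohexa-2,4-dien-1-yl]methyl benzoate
Product: 9 5α,6α-epoxide of 8 (C1–OH, C2–OTBS and the C5–C6 epoxide oxygen all α; C3=C4; C7–OBz)
Conditions: VO(acac)2 (5 mol %), t-BuOOH (1.2 equiv, decane), CH2Cl2, 0 °C → rt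
Reagents that add atoms: tert-butyl hydroperoxide, CC(C)(C)OO
Why: In this vanadium-catalysed hydroxyl-directed epoxidation the vanadate ester of the C1 hydroxyl holds the peroxide over the allylic C5=C6 bond, so oxygen should arrive on the α face and set C5 and C6 syn to C1–OH; C3=C4 has no allylic hydroxyl and is screened on that face by the C2 silyl ether.

Step 7
Reactants: 9 5α,6α-epoxide of 8
Product: 10 epoxy diol (C1–OH α, C2–OH α, 5α,6α-epoxide, C3=C4, C7–OBz)
Conditions: TBAF, AcOH (1:1), THF, 0 °C → rt
Reagents that add atoms: none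
Why: Fluoride cleavage of the silyl ether, buffered with acetic acid, should free the C2 hydroxyl without benzoate migration and without the acid-type opening of the vinyl epoxide that an HF reagent would risk.

Step 8
Reactants: 10 epoxy diol
Product: 11 epoxy enone (C2 ketone conjugated with C3=C4, 5α,6α-epoxide, C1–OH α, C7–OBz)
Conditions: IBX (2 equiv), DMSO, rt
Reagents that add atoms: none
Why: IBX oxidises the secondary allylic C2 hydroxyl and is chosen because it should give the α-hydroxy ketone from a 1,2-diol without glycol cleavage; the enone has no α-hydrogen (C1 quaternary, C3 sp2), so it should not epimerise or eliminate.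

Step 9
Reactants: 11 epoxy enone
Product: 12 trans-diol epoxide (C1–OH α, C2–OH β, 5α,6α-epoxide, C3=C4, C7–OBz)
Conditions: Me4NBH(OAc)3 (5 equiv), MeCN/AcOH 3:1, −30 °C
Reagents that add atoms: none
Why: In this hydroxyl-directed (Evans–Saksena) reduction the C1 hydroxyl exchanges onto boron and the alkoxydiacetoxyborohydride should deliver hydride to the adjacent carbonyl from the α face, placing the new C2 hydroxyl β (trans to C1–OH) by 1,2-reduction, while the unbound benzoate carbonyl is inert to this weak hydride donor.

Step 10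
Reactants: 12 trans-diol epoxide; 13 acetic anhydride
Product: 14 epoxy acetate (C2–OAc β, C1–OH α, 5α,6α-epoxide, C3=C4, C7–OBz)
Conditions: Ac2O (1.5 equiv), pyridine, DMAP (cat.), CH2Cl2, 0 °C
Reagents that add atoms: acetic anhydride (13), CC(=O)OC(C)=O
Why: Acylation of the secondary C2 hydroxyl should be selective over the tertiary C1 hydroxyl, and the basic medium leaves the vinyl epoxide intact.

Step 11
Reactants: 14 epoxy acetate; 15 acetic acid
Product: 16 [(1S,2S,3R,6S)-2,3-diacetoxy-1,6-dihydroxycyclohex-4-en-1-yl]methyl benzoate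
Conditions: Pd(PPh3)4 (5 mol %), AcOH (3 equiv), THF, 0 °C → rt
Reagents that add atoms: acetic acid (15), CC(=O)O
Why: In this Pd(0)-catalysed vinyl epoxide opening (Tsuji–Trost type) palladium ionises the allylic C5–O bond with inversion to a β-face π-allyl complex over C3–C5, and acetate should attack C3, the terminus remote from the C6 alkoxide, anti to palladium, so that C3–OAc and C6–OH both end up α (cis-1,4, net retention) with the alkene at C4=C5.

Step 12
Reactants: 16 [(1S,2S,3R,6S)-2,3-diacetoxy-1,6-dihydroxycyclohex-4-en-1-yl]methyl benzoate; 7 benzoyl chloride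
Product: 17 [(1S,2S,3R,6S)-2,3-diacetoxy-6-(benzoyloxy)-1-hydroxycyclohex-4-en-1-yl]methyl benzoate
Conditions: BzCl (1.5 equiv), pyridine, DMAP (cat.), CH2Cl2, 0 °C → rt
Reagents that add atoms: benzoyl chloride (7), O=C(Cl)c1ccccc1
Why: DMAP-catalysed acylation should benzoylate the secondary allylic C6 hydroxyl while the tertiary C1 hydroxyl stays free, and no stereocentre is touched.

## Compound list

1 | benzoic acid | OC(=O)c1ccccc1 | starting material
2 | dioxygen | O=O | starting material
3 | (1S,2R)-1,2-dihydroxycyclohexa-3,5-diene-1-carboxylic acid | C1=CC=C[C@@](O)(C(=O)O)[C@@H]1O | intermediate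
4 | methyl (1S,2R)-1,2-dihydroxycyclohexa-3,5-diene-1-carboxylate | C1=CC=C[C@@](O)(C(=O)OC)[C@@H]1O | intermediate
5 | methyl (1S,2R)-2-(tert-butyldimethylsilyloxy)-1-hydroxycyclohexa-3,5-diene-1-carboxylate | C1=CC=C[C@@](O)(C(=O)OC)[C@@H]1O[Si](C)(C)C(C)(C)C | intermediate
6 | (1R,6R)-6-(tert-butyldimethylsilyloxy)-1-(hydroxymethyl)cyclohexa-2,4-dien-1-ol | C1=CC=C[C@@](O)(CO)[C@@H]1O[Si](C)(C)C(C)(C)C | intermediate
7 | benzoyl chloride | O=C(Cl)c1ccccc1 | starting material
8 | [(1R,6R)-6-(tert-butyldimethylsilyloxy)-1-hydroxycyclohexa-2,4-dien-1-yl]methyl benzoate | C1=CC=C[C@@](O)(COC(=O)c2ccccc2)[C@@H]1O[Si](C)(C)C(C)(C)C | intermediate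
9 | 5α,6α-epoxide of 8 (C1–OH, C2–OTBS and epoxide oxygen all α; C3=C4; C7–OBz) | C1=C[C@@H]2O[C@@H]2[C@@](O)(COC(=O)c3ccccc3)[C@@H]1O[Si](C)(C)C(C)(C)C | intermediate
10 | epoxy diol (C1–OH α, C2–OH α, 5α,6α-epoxide, C3=C4, C7–OBz) | C1=C[C@@H]2O[C@@H]2[C@@](O)(COC(=O)c3ccccc3)[C@@H]1O | intermediate
11 | epoxy enone (C2=O conjugated with C3=C4, 5α,6α-epoxide, C1–OH α, C7–OBz) | C1=C[C@@H]2O[C@@H]2[C@@](O)(COC(=O)c3ccccc3)C1=O | intermediate
12 | trans-diol epoxide (C1–OH α, C2–OH β, 5α,6α-epoxide, C3=C4, C7–OBz) | C1=C[C@@H]2O[C@@H]2[C@@](O)(COC(=O)c3ccccc3)[C@H]1O | intermediate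
13 | acetic anhydride | CC(=O)OC(C)=O | starting material
14 | epoxy acetate (C2–OAc β, C1–OH α, 5α,6α-epoxide, C3=C4, C7–OBz) | C1=C[C@@H]2O[C@@H]2[C@@](O)(COC(=O)c3ccccc3)[C@H]1OC(C)=O | intermediate
15 | acetic acid | CC(=O)O | starting material
16 | [(1S,2S,3R,6S)-2,3-diacetoxy-1,6-dihydroxycyclohex-4-en-1-yl]methyl benzoate | CC(=O)O[C@@H]1C=C[C@H](O)[C@@](O)(COC(=O)c2ccccc2)[C@H]1OC(C)=O | intermediate
17 | [(1S,2S,3R,6S)-2,3-diacetoxy-6-(benzoyloxy)-1-hydroxycyclohex-4-en-1-yl]methyl benzoate | CC(=O)O[C@@H]1C=C[C@H](OC(=O)c2ccccc2)[C@@](O)(COC(=O)c2ccccc2)[C@H]1OC(C)=O | target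

## Step count and risks

Total step count: 12. Longest linear sequence: 12 steps (fully linear from benzoic acid).

Steps most likely to fail:

1. Step 11. Acetate may be captured at C5, next to the new C6 alkoxide (1,2-opening), because the C3 terminus is deactivated by the acetoxy group on C2; palladium may also slowly ionise the allylic C2 acetate. The fallback fixes the regiochemistry by a sigmatropic shift instead of by nucleophile choice. It sets out from 14: sodium phenylselenide (PhSeSePh, NaBH4, EtOH, 0 °C) should open the epoxide at the allylic carbon C5 with inversion to the 5β-phenylselanyl-6α-alcohol F1. Benzoylation (BzCl, pyridine) should give the C6 benzoate F2. Oxidation (H2O2, pyridine, CH2Cl2, 0 °C) should give the allyl selenoxide, which rearranges [2,3] suprafacially and after selenenate cleavage gives the 3β-hydroxy-4-ene F3, the C3 epimer of the 3-deacetyl target. Mitsunobu esterification with acetic acid (PPh3, DIAD, toluene, 0 °C) should then invert C3 and come back to the route at 17.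

2. Step 9. Hydride may reach the enone from the β face without first binding to the C1 hydroxyl, which returns the cis-diol, or the acetic acid medium may open the vinyl epoxide. The fallback replaces redox inversion by SN2 inversion and makes no new compound (F0). It sets out from 10: Mitsunobu reaction with acetic acid (PPh3, DIAD, AcOH, toluene, 0 °C → rt) should activate the secondary allylic C2 hydroxyl (the tertiary C1 hydroxyl cannot be displaced) and bring in acetate with inversion. It comes back to the route at 14, and steps 8–10 are dropped.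

3. Step 6. Oxygen transfer may be slow at the hindered tertiary vanadate, may spill over to C3=C4, or the Lewis-acidic metal may open the vinyl epoxide as it forms. The fallback replaces the epoxide by a cyclic carbonate that generates the same π-allyl intermediate. It sets out from 8:
   - Hydrogen-bond-directed dihydroxylation (OsO4·TMEDA, CH2Cl2, −78 °C; then aq. Na2SO3) should give the all-α 1,5,6-triol F4.
   - Carbonyldiimidazole should close the secondary 5,6-diol to the cyclic carbonate F5.
   - F5 is carried through the operations of steps 7–10: TBAF/AcOH gives the diol carbonate F6, IBX the enone carbonate F7, Me4NBH(OAc)3 the trans-diol carbonate F8, and Ac2O/pyridine the C2 β-acetate carbonate F9.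
   - With Pd(PPh3)4/AcOH, F9 should ionise at C5 with loss of CO2 and come back to the route at 16.

Further compounds
F1 | step 11 | 5β-phenylselanyl-6α-hydroxy compound from 14 (C2–OAc β, C1–OH α, C3=C4, C7–OBz) | C1=C[C@@H]([Se]c2ccccc2)[C@H](O)[C@@](O)(COC(=O)c2ccccc2)[C@H]1OC(C)=O
F2 | step 11 | C6 benzoate of F1 | C1=C[C@@H]([Se]c2ccccc2)[C@H](OC(=O)c2ccccc2)[C@@](O)(COC(=O)c2ccccc2)[C@H]1OC(C)=O
F3 | step 11 | 3β-hydroxy-4-ene (C3 epimer of the 3-deacetyl target; C2–OAc β, C6–OBz α, C1–OH α, C7–OBz) | O[C@H]1C=C[C@H](OC(=O)c2ccccc2)[C@@](O)(COC(=O)c2ccccc2)[C@H]1OC(C)=O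
F0 | step 9 | none | none
F4 | step 6 | all-α 1,5,6-triol from 8 (C2–OTBS α, C3=C4, C7–OBz) | C1=C[C@H](O)[C@H](O)[C@@](O)(COC(=O)c2ccccc2)[C@@H]1O[Si](C)(C)C(C)(C)C
F5 | step 6 | 5α,6α-cyclic carbonate of F4 | C1=C[C@@H]2OC(=O)O[C@@H]2[C@@](O)(COC(=O)c3ccccc3)[C@@H]1O[Si](C)(C)C(C)(C)C
F6 | step 6 | desilylated carbonate (C1–OH α, C2–OH α) | C1=C[C@@H]2OC(=O)O[C@@H]2[C@@](O)(COC(=O)c3ccccc3)[C@@H]1O
F7 | step 6 | enone carbonate (C2=O conjugated with C3=C4) | C1=C[C@@H]2OC(=O)O[C@@H]2[C@@](O)(COC(=O)c3ccccc3)C1=O
F8 | step 6 | trans-diol carbonate (C2–OH β) | C1=C[C@@H]2OC(=O)O[C@@H]2[C@@](O)(COC(=O)c3ccccc3)[C@H]1O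
F9 | step 6 | C2 β-acetate carbonate | C1=C[C@@H]2OC(=O)O[C@@H]2[C@@](O)(COC(=O)c3ccccc3)[C@H]1OC(C)=O
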